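**Retrosynthetic overview**
- The strategy rests on the ring-cis (4Z) alkene C4=C5, held between the oxygen-bearing C3 and C6 and lying 1,5 to the C1–C10 epoxide (a masked E alkene) of the ten-membered carbocycle. A notional C1–C6 bond folds C1–C6, C15 and C9/C10/C14 onto the skeleton of carvone (carbonyl at C3, enone alkene at C4=C5, isopropenyl on C1).
- Late stage: the C3 silyl ether is removed, C15 is hydroxylated, C1=C10 is epoxidised and O8 is acylated on an 8-hydroxy-6,12-olide. That lactone comes from a 6,8,12-triol by oxidative lactonisation, with the C8 hydroxyl unmasked from a C8–Si bond.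
- Key disconnection: the C8–C9 bond of a silyl cyclodecadienone is cut in the anionic oxy-Cope sense with C1–C6 re-formed, which leads back to a trans-1,2-dialkenylcyclohexenol.
- That carbinol is split at C6–C7 into a 4-silyloxy-isopiperitenone (from (R)-carvone) and a 1-silylbuta-1,3-dien-2-yl metal that carries C7, C8 and C11–C13 (from ethynylmagnesium bromide and 2-bromoallyl alcohol).
- Ring order: the cyclohexene is bought, then expanded to the ten-membered carbocycle, then the γ-lactone is closed, then the epoxide is formed.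

Key step: step 11

Assumption: germacranolide numbering is used throughout (C1–C10 carbocycle, C11–C13 lactone carbons, C14 on C10, C15 on C4; α/β as in the usual projection with H7 α). Facial outcomes in the ten-membered ring are predictions based on attack at the peripheral face.

Step 1
Reactants: 1 (R)-(−)-carvone
Product: 2 (1R,5R)-cis-carveol
Conditions: NaBH4, CeCl3·7H2O, MeOH, −78 to 0 °C
Reagents that add atoms: none
Why: Luche 1,2-reduction with axial hydride delivery to the carvone half-chair should give the cis alcohol, so the new carbinol centre (R) is set by the existing isopropenyl-bearing centre.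

Step 2
Reactants: 2 (1R,5R)-cis-carveol
Product: 3 (1S,5R)-trans-carveyl 4-nitrobenzoate
Conditions: 4-nitrobenzoic acid, PPh3, DIAD, THF, 0 °C to rt
Reagents that add atoms: 4-nitrobenzoic acid O=C(O)c1ccc(cc1)[N+](=O)[O-]
Why: Mitsunobu esterification, in which SN2 displacement of the oxyphosphonium by the carboxylate inverts the carbinol centre to S, the configuration needed at C3 of the target (oxygen now trans to isopropenyl).

Step 3
Reactants: 3 (1S,5R)-trans-carveyl 4-nitrobenzoate
Product: 4 (1S,5R)-trans-carveol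
Conditions: K2CO3 (cat.), MeOH, rt
Reagents that add atoms: none
Why: Base-catalysed transesterification removes the electron-poor aroyl group by acyl–oxygen cleavage, so the carbinol centre is not touched.

Step 4
Reactants: 4 (1S,5R)-trans-carveol
Product: 5 (1S,5R)-trans-carveol triisopropylsilyl ether
Conditions: TIPSOTf, 2,6-lutidine, CH2Cl2, 0 °C
Reagents that add atoms: triisopropylsilyl triflate CC(C)[Si](OS(=O)(=O)C(F)(F)F)(C(C)C)C(C)C
Why: Silyl triflate/lutidine silylation of a hindered secondary allylic alcohol; the triisopropylsilyl ether is chosen to last through organometallic, hydride, peroxide and brief fluoride steps.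

Step 5
Reactants: 5 (1S,5R)-trans-carveol triisopropylsilyl ether
Product: 6 (4S,6R)-3-methyl-6-(prop-1-en-2-yl)-4-(triisopropylsilyloxy)cyclohex-2-en-1-one
Conditions: CrO3, 3,5-dimethylpyrazole, CH2Cl2, −20 °C; neutral work-up, used promptly
Reagents that add atoms: chromium trioxide O=[Cr](=O)=O
Why: Chromium trioxide–3,5-dimethylpyrazole allylic oxidation should convert the only free ring allylic methylene (future C6) into the conjugated ketone, the silyloxy-bearing C3–H being shielded and deactivated; cold neutral conditions should leave the α-stereocentre (future C1) intact.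

Step 6
Reactants: 7 ethynylmagnesium bromide
Product: 8 benzyl(ethynyl)dimethylsilane
Conditions: benzylchlorodimethylsilane, THF, 0 °C to rt
Reagents that add atoms: benzylchlorodimethylsilane C[Si](C)(Cl)Cc1ccccc1
Why: Nucleophilic substitution at silicon by the acetylide Grignard reagent (C-silylation).

Step 7
Reactants: 8 benzyl(ethynyl)dimethylsilane; 9 2-bromoprop-2-en-1-ol (2-bromoallyl alcohol)
Product: 10 4-[benzyl(dimethyl)silyl]-2-methylidenebut-3-yn-1-ol
Conditions: PdCl2(PPh3)2 (cat.), CuI (cat.), i-Pr2NH, THF, rt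
Reagents that add atoms: none
Why: Sonogashira coupling of the terminal alkyne with the vinyl bromide; the alkynyl C–Si bond and the free alcohol are tolerated.

Step 8
Reactants: 10 4-[benzyl(dimethyl)silyl]-2-methylidenebut-3-yn-1-ol
Product: 11 tert-butyldiphenylsilyl ether of 10
Conditions: TBDPSCl, imidazole, CH2Cl2, rt
Reagents that add atoms: tert-butylchlorodiphenylsilane CC(C)(C)[Si](Cl)(c1ccccc1)c1ccccc1
Why: Standard silylation of the primary alcohol; the bulky silyl group is chosen so that it should not migrate later to a neighbouring carbanion or alkoxide.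

Step 9
Reactants: 11 tert-butyldiphenylsilyl ether of 10
Product: 12 (E)-1-[benzyl(dimethyl)silyl]-2-(tributylstannyl)-3-[(tert-butyldiphenylsilyloxy)methyl]buta-1,3-diene (Si trans to Sn)
Conditions: Bu3SnH, PdCl2(PPh3)2 (cat.), THF, 0 °C to rt
Reagents that add atoms: tributyltin hydride CCCC[SnH](CCCC)CCCC
Why: Palladium-catalysed hydrostannation adds H and Sn syn across the alkyne, with tin expected on the carbon conjugated to the vinyl group and remote from the bulky silyl group, so that silicon ends up trans to tin.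

Step 10
Reactants: 12 (E)-1-silyl-2-stannyl diene; 6 (4S,6R)-4-silyloxy-isopiperitenone
Product: 15 trans-1,2-dialkenylcyclohexenol (hydroxyl cis to isopropenyl; dienyl trans to isopropenyl), via dienyllithium 13 (not isolated), via dienylcerium dichloride 14 (not isolated)
Conditions: n-BuLi, THF, −78 °C; anhydrous CeCl3, THF, −78 °C; then 6, −78 to −40 °C; pH 7 buffer
Reagents that add atoms: none
Why: Tin–lithium exchange with retention of alkene geometry, transmetalation to the weakly basic organocerium to suppress enolisation, and 1,2-addition along the equatorial trajectory trans to the adjacent isopropenyl group should set the carbinol centre with both alkenyl groups equatorial.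

Step 11
Reactants: 15 trans-1,2-dialkenylcyclohexenol
Product: 18 (1(10)E,4Z)-8β-[benzyl(dimethyl)silyl]-12-(tert-butyldiphenylsilyloxy)-3β-(triisopropylsilyloxy)germacra-1(10),4,11(13)-trien-6-one (H7 α), via potassium alkoxide 16 (not isolated), via potassium dienolate 17 (not isolated)
Conditions: KH, 18-crown-6, THF, 0 °C to rt; then −78 °C, AcOH in THF; cold pH 7 work-up
Reagents that add atoms: none
Why: Deprotonation gives the potassium alkoxide, whose charge weakens the doubly allylic C1–C6 bond, so the 1,5-diene C8=C7–C6–C1–C10=C9 undergoes an anionic oxy-Cope [3,3] shift that forms C8–C9 as C1–C6 breaks and ends irreversibly in the dienolate. The closest known reaction type is the anionic oxy-Cope ring expansion of trans-1,2-dialkenylcyclohexanols to (E)-cyclodec-5-enones. The ten-membered carbocycle is thus closed by a four-atom ring expansion of the cyclohexene through a six-centre chair, not by an end-to-end macrocyclisation, and the 4Z alkene is the old ring alkene carried over unchanged. C8 is set by chirality transfer from C1: with both alkenyl groups equatorial only one chair is open, the E vinylsilane puts silicon equatorial in it, and the same chair gives the E geometry at C1=C10. C7 is set in the quench, where acetic acid at −78 °C should protonate the α-carbon of the dienolate on the face turned away from the transannular C1=C10 unit. The step needs one chair sense, the [3,3] path over [1,3] shift or fragmentation, and α- over γ-protonation; these are secured by the diequatorial alkenyl groups (held by the pseudoaxial C3 silyl ether next to the C4 methyl), by the concerted chair geometry, and by a kinetic low-temperature quench.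

Step 12
Reactants: 18 silyl germacratrien-6-one (crude, used at once)
Product: 19 8β-[benzyl(dimethyl)silyl]-12-(tert-butyldiphenylsilyloxy)-3β-(triisopropylsilyloxy)germacra-1(10)E,4Z,11(13)-trien-6α-ol
Conditions: i-Bu2AlH, CH2Cl2, −78 °C; aqueous potassium sodium tartrate
Reagents that add atoms: none
Why: 1,2-Reduction of the ketone by the aluminium hydride at low temperature, before the β,γ-alkene can move into conjugation; hydride should arrive on the peripheral face of the carbonyl in the ring conformer produced by the rearrangement, which places the new hydroxyl at C6 α (H6 β).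

Step 13
Reactants: 19 8β-silyl germacratrien-6α-ol
Product: 21 3β-(triisopropylsilyloxy)germacra-1(10)E,4Z,11(13)-triene-6α,8β,12-triol, via fluorosilane diol 20 (not isolated)
Conditions: Bu4NF, THF, 0 °C, brief; then KHCO3, 30% H2O2, MeOH/THF, rt
Reagents that add atoms: hydrogen peroxide OO
Why: Fluoride cleaves the benzyl–silicon bond and the primary silyl ether, and the fluorosilane then undergoes Tamao–Fleming oxidation, in which C8 migrates from silicon to oxygen with retention so that the 8β-silyl group becomes the 8β-hydroxyl; the hindered secondary triisopropylsilyl ether should outlast the brief cold fluoride treatment.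

Step 14
Reactants: 21 6α,8β,12-triol
Product: 24 8β-hydroxy-3β-(triisopropylsilyloxy)germacra-1(10)E,4Z,11(13)-trien-12,6α-olide, via hydroxy enal 22 (not isolated), via lactol 23 (not isolated)
Conditions: TEMPO (cat.), PhI(OAc)2, CH2Cl2, rt
Reagents that add atoms: none
Why: TEMPO/PhI(OAc)2 oxidative lactonisation: the primary allylic alcohol is oxidised chemoselectively, the enal is trapped as a lactol and oxidised on to the α-methylene lactone; trans-fused closure onto O6 is expected to win over cis-fused closure onto O8, and no stereocentre is touched.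

Step 15
Reactants: 24 8β-hydroxy 6,12-olide; 25 methacrylic anhydride
Product: 26 8β-methacryloyloxy-3β-(triisopropylsilyloxy)germacra-1(10)E,4Z,11(13)-trien-12,6α-olide
Conditions: DMAP, Et3N, CH2Cl2, 0 °C to rt
Reagents that add atoms: none
Why: DMAP-catalysed acyl transfer (Steglich-type esterification) to the only free hydroxyl.

Step 16
Reactants: 26 8β-methacrylate
Product: 27 1β,10α-epoxy-8β-methacryloyloxy-3β-(triisopropylsilyloxy)germacra-4Z,11(13)-dien-12,6α-olide
Conditions: mCPBA, NaHCO3, CH2Cl2, 0 °C
Reagents that add atoms: 3-chloroperoxybenzoic acid OOC(=O)c1cccc(Cl)c1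
Why: Prilezhaev epoxidation of C1=C10, the only electron-rich alkene that is neither conjugated nor flanked by oxygen; syn delivery of oxygen to its peripheral face in the lactone-constrained ring (C14 on the β side) should set C1 and C10 as the trans 1β,10α-epoxide.

Step 17
Reactants: 27 1β,10α-epoxide
Product: 28 1β,10α-epoxy-15-hydroxy-8β-methacryloyloxy-3β-(triisopropylsilyloxy)germacra-4Z,11(13)-dien-12,6α-olide
Conditions: SeO2 (cat.), t-BuOOH, CH2Cl2, rt
Reagents that add atoms: tert-butyl hydroperoxide CC(C)(C)OO; selenium dioxide O=[Se]=O (catalytic oxygen carrier)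
Why: Selenium dioxide allylic hydroxylation (Riley oxidation: ene reaction then [2,3]-sigmatropic shift) should attack the only remaining unconjugated alkene at the substituent on its disubstituted carbon that lies cis to H5, which is C15 because C3 already carries oxygen, and return the alkene with its 4Z geometry.

Step 18
Reactants: 28 15-hydroxy silyl ether
Product: 29 target CNP0496616.1 (1β,10α-epoxy-3β,15-dihydroxy-8β-methacryloyloxygermacra-4Z,11(13)-dien-12,6α-olide)
Conditions: HF·pyridine, pyridine, THF, 0 °C to rt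
Reagents that add atoms: none
Why: Fluoride-mediated cleavage of the silyl ether under buffered, weakly acidic conditions that should spare the epoxide, both unsaturated esters and the primary allylic alcohol.

**Compound list**
1 | (R)-(−)-carvone | CC1=CC[C@H](CC1=O)C(C)=C | starting material
2 | (1R,5R)-cis-carveol | C1C=C(C)[C@H](O)C[C@@H]1C(C)=C | intermediate
3 | (1S,5R)-trans-carveyl 4-nitrobenzoate | C1C=C(C)[C@@H](OC(=O)c2ccc(cc2)[N+](=O)[O-])C[C@@H]1C(C)=C | intermediate
4 | (1S,5R)-trans-carveol | C1C=C(C)[C@@H](O)C[C@@H]1C(C)=C | intermediate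
5 | (1S,5R)-trans-carveol triisopropylsilyl ether | C1C=C(C)[C@@H](O[Si](C(C)C)(C(C)C)C(C)C)C[C@@H]1C(C)=C | intermediate
6 | (4S,6R)-3-methyl-6-(prop-1-en-2-yl)-4-(triisopropylsilyloxy)cyclohex-2-en-1-one (silyloxy trans to isopropenyl) | O=C1C=C(C)[C@@H](O[Si](C(C)C)(C(C)C)C(C)C)C[C@@H]1C(C)=C | intermediate
7 | ethynylmagnesium bromide | C#C[Mg]Br | starting material
8 | benzyl(ethynyl)dimethylsilane | C#C[Si](C)(C)Cc1ccccc1 | intermediate
9 | 2-bromoprop-2-en-1-ol | OCC(Br)=C | starting material
10 | 4-[benzyl(dimethyl)silyl]-2-methylidenebut-3-yn-1-ol | C[Si](C)(Cc1ccccc1)C#CC(=C)CO | intermediate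
11 | tert-butyldiphenylsilyl ether of 10 | C[Si](C)(Cc1ccccc1)C#CC(=C)CO[Si](c1ccccc1)(c1ccccc1)C(C)(C)C | intermediate
12 | (E)-1-[benzyl(dimethyl)silyl]-2-(tributylstannyl)-3-[(tert-butyldiphenylsilyloxy)methyl]buta-1,3-diene | CCCC[Sn](CCCC)(CCCC)/C(=C/[Si](C)(C)Cc1ccccc1)C(=C)CO[Si](c1ccccc1)(c1ccccc1)C(C)(C)C | intermediate
13 | dien-2-yllithium from 12 (Li in place of Sn, geometry retained) | [Li]/C(=C/[Si](C)(C)Cc1ccccc1)C(=C)CO[Si](c1ccccc1)(c1ccccc1)C(C)(C)C | intermediate
14 | dien-2-ylcerium dichloride | Cl[Ce](Cl)/C(=C/[Si](C)(C)Cc1ccccc1)C(=C)CO[Si](c1ccccc1)(c1ccccc1)C(C)(C)C | intermediate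
15 | trans-1,2-dialkenylcyclohexenol: 1-(silyldienyl)-3-methyl-6-isopropenyl-4-(triisopropylsilyloxy)cyclohex-2-en-1-ol, hydroxyl cis and dienyl trans to isopropenyl | O[C@]1(/C(=C/[Si](C)(C)Cc2ccccc2)C(=C)CO[Si](c2ccccc2)(c2ccccc2)C(C)(C)C)C=C(C)[C@@H](O[Si](C(C)C)(C(C)C)C(C)C)C[C@@H]1C(C)=C | intermediate
16 | potassium alkoxide of 15 | [K+].[O-][C@]1(/C(=C/[Si](C)(C)Cc2ccccc2)C(=C)CO[Si](c2ccccc2)(c2ccccc2)C(C)(C)C)C=C(C)[C@@H](O[Si](C(C)C)(C(C)C)C(C)C)C[C@@H]1C(C)=C | intermediate
17 | ring-expanded potassium dienolate (C6 enolate, C6=C7, 8β-silyl) | C[Si](C)(Cc2ccccc2)[C@@H]1C/C(C)=C/C[C@H](O[Si](C(C)C)(C(C)C)C(C)C)/C(C)=C\C(\[O-])=C1/C(=C)CO[Si](c2ccccc2)(c2ccccc2)C(C)(C)C.[K+] | intermediate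
18 | (1(10)E,4Z)-8β-[benzyl(dimethyl)silyl]-12-(tert-butyldiphenylsilyloxy)-3β-(triisopropylsilyloxy)germacra-1(10),4,11(13)-trien-6-one, H7 α | C[Si](C)(Cc2ccccc2)[C@@H]1C/C(C)=C/C[C@H](O[Si](C(C)C)(C(C)C)C(C)C)/C(C)=C\C(=O)[C@@H]1C(=C)CO[Si](c2ccccc2)(c2ccccc2)C(C)(C)C | intermediate
19 | corresponding 6α-ol | C[Si](C)(Cc2ccccc2)[C@@H]1C/C(C)=C/C[C@H](O[Si](C(C)C)(C(C)C)C(C)C)/C(C)=C\[C@@H](O)[C@@H]1C(=C)CO[Si](c2ccccc2)(c2ccccc2)C(C)(C)C | intermediate
20 | 8β-(fluorodimethylsilyl)-3β-(triisopropylsilyloxy)germacratriene-6α,12-diol | C[Si](C)(F)[C@@H]1C/C(C)=C/C[C@H](O[Si](C(C)C)(C(C)C)C(C)C)/C(C)=C\[C@@H](O)[C@@H]1C(=C)CO | intermediate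
21 | 3β-(triisopropylsilyloxy)germacra-1(10)E,4Z,11(13)-triene-6α,8β,12-triol | O[C@@H]1C/C(C)=C/C[C@H](O[Si](C(C)C)(C(C)C)C(C)C)/C(C)=C\[C@@H](O)[C@@H]1C(=C)CO | intermediate
22 | 6α,8β-dihydroxy-3β-(triisopropylsilyloxy)germacratrien-12-al | O[C@@H]1C/C(C)=C/C[C@H](O[Si](C(C)C)(C(C)C)C(C)C)/C(C)=C\[C@@H](O)[C@@H]1C(=C)C=O | intermediate
23 | 6α,12-lactol (C12 hemiacetal, configuration at C12 open) | O[C@@H]1C/C(C)=C/C[C@H](O[Si](C(C)C)(C(C)C)C(C)C)/C(C)=C\[C@H]2OC(O)C(=C)[C@@H]21 | intermediate
24 | 8β-hydroxy-3β-(triisopropylsilyloxy)germacra-1(10)E,4Z,11(13)-trien-12,6α-olide | O[C@@H]1C/C(C)=C/C[C@H](O[Si](C(C)C)(C(C)C)C(C)C)/C(C)=C\[C@H]2OC(=O)C(=C)[C@@H]21 | intermediate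
25 | methacrylic anhydride | C=C(C)C(=O)OC(=O)C(C)=C | starting material
26 | 8β-methacryloyloxy-3β-(triisopropylsilyloxy)germacra-1(10)E,4Z,11(13)-trien-12,6α-olide | C=C(C)C(=O)O[C@@H]1C/C(C)=C/C[C@H](O[Si](C(C)C)(C(C)C)C(C)C)/C(C)=C\[C@H]2OC(=O)C(=C)[C@@H]21 | intermediate
27 | 1β,10α-epoxide of 26 | C=C(C)C(=O)O[C@@H]1C[C@@]2(C)O[C@@H]2C[C@H](O[Si](C(C)C)(C(C)C)C(C)C)/C(C)=C\[C@H]2OC(=O)C(=C)[C@@H]21 | intermediate
28 | 15-hydroxy derivative of 27 | C=C(C)C(=O)O[C@@H]1C[C@@]2(C)O[C@@H]2C[C@H](O[Si](C(C)C)(C(C)C)C(C)C)/C(CO)=C\[C@H]2OC(=O)C(=C)[C@@H]21 | intermediate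
29 | CNP0496616.1 (1β,10α-epoxy-3β,15-dihydroxy-8β-methacryloyloxygermacra-4Z,11(13)-dien-12,6α-olide) | C=C(C)C(=O)O[C@@H]1C[C@@]2(C)O[C@@H]2C[C@H](O)/C(CO)=C\[C@H]2OC(=O)C(=C)[C@@H]21 | target

**Totals**
Total step count: 18.
Longest linear sequence: 14 steps (steps 1–5, then 10–18, from (R)-carvone).

**Steps most likely to fail**

Step 11 (ring expansion and quench). The alkoxide may fragment or follow a [1,3] path instead of the concerted [3,3] shift, and the free potassium dienolate may be protonated at the γ-carbon (C13) or on the wrong face of C7. The fallback is the neutral silyloxy variant and sets out from carbinol 15. N-(Trimethylsilyl)imidazole should give the trimethylsilyl ether F1. Heating F1 in base-washed glassware (o-dichlorobenzene, about 180 °C) should effect the concerted siloxy-Cope shift through the same chair to the ring-expanded trimethylsilyl dienol ether F2. MeLi in THF at 0 °C then releases the lithium dienolate F3, a tighter ion pair than the potassium species, which is quenched with acetic acid at −78 °C. The fallback returns to the route at ketone 18.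

Step 10 (dienyl addition). The hindered dienyl metal may enolise the α'-allylic ketone, the tin–lithium exchange may be incomplete, silyl migration from oxygen to the carbanion may intervene, or the nucleophile may add on the wrong face. The fallback builds the diene on the ring and sets out from enone 6 and alkyne 8. The lithium acetylide of 8 (n-BuLi, then CeCl3) is a slim, weakly basic nucleophile and should add trans to the isopropenyl group to give the propargylic alcohol F4. Hydroxyl-directed ruthenium-catalysed trans-hydrostannation ([Cp*RuCl]4, Bu3SnH, CH2Cl2) should place tin on the carbinol-side alkyne carbon (C7) with H8 anti, giving the α-stannyl alkenol F5 with tin cis to silicon. Stille coupling (Pd(PPh3)4, CuI, CsF, DMF) with 2-bromoallyl tert-butyldiphenylsilyl ether F6 (from 9, TBDPSCl, imidazole) proceeds with retention. The fallback returns to the route at carbinol 15 and also avoids the regiochemical question of step 9.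

Step 5 (allylic oxidation). Oxidation may occur at competing allylic sites (C3–H, the tertiary C1–H, the methyl groups), or the new α-centre may epimerise or the isopropenyl alkene move into conjugation under the oxidant. The fallback places the ketone by an epoxide/selenoxide/transposition sequence and sets out from trans-carveol 4. Hydroxyl-directed epoxidation (VO(acac)2, t-BuOOH, CH2Cl2) should give the syn epoxy alcohol F7, which is silylated (TIPSOTf, 2,6-lutidine) to the epoxy silyl ether F8. Sodium phenylselenide (PhSeSePh, NaBH4, EtOH) opens the epoxide at the secondary carbon to the hydroxy selenide F9. Oxidation with H2O2 and selenoxide syn-elimination away from the carbinol gives the tertiary allylic alcohol F10 with the alkene at C5=C6. Babler–Dauben oxidative transposition with pyridinium chlorochromate (C5H5NH[CrO3Cl], CH2Cl2) then moves oxygen to C6. The fallback returns to the route at enone 6.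

**Further compounds**
F1 | step 11 | trimethylsilyl ether of carbinol 15 | C[Si](C)(C)O[C@]1(/C(=C/[Si](C)(C)Cc2ccccc2)C(=C)CO[Si](c2ccccc2)(c2ccccc2)C(C)(C)C)C=C(C)[C@@H](O[Si](C(C)C)(C(C)C)C(C)C)C[C@@H]1C(C)=C
F2 | step 11 | ring-expanded trimethylsilyl dienol ether (C6 O-silyl, C6=C7) | C[Si](C)(Cc2ccccc2)[C@@H]1C/C(C)=C/C[C@H](O[Si](C(C)C)(C(C)C)C(C)C)/C(C)=C\C(\O[Si](C)(C)C)=C1/C(=C)CO[Si](c2ccccc2)(c2ccccc2)C(C)(C)C
F3 | step 11 | ring-expanded lithium dienolate | C[Si](C)(Cc2ccccc2)[C@@H]1C/C(C)=C/C[C@H](O[Si](C(C)C)(C(C)C)C(C)C)/C(C)=C\C(\[O-])=C1/C(=C)CO[Si](c2ccccc2)(c2ccccc2)C(C)(C)C.[Li+]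
F4 | step 10 | propargylic alcohol: 1-{[benzyl(dimethyl)silyl]ethynyl}-3-methyl-6-isopropenyl-4-(triisopropylsilyloxy)cyclohex-2-en-1-ol, alkynyl trans to isopropenyl | O[C@]1(C#C[Si](C)(C)Cc2ccccc2)C=C(C)[C@@H](O[Si](C(C)C)(C(C)C)C(C)C)C[C@@H]1C(C)=C
F5 | step 10 | α-stannyl alkenol: tributylstannyl on the carbinol-side alkene carbon, tin cis to silicon | O[C@]1(/C(=C/[Si](C)(C)Cc2ccccc2)[Sn](CCCC)(CCCC)CCCC)C=C(C)[C@@H](O[Si](C(C)C)(C(C)C)C(C)C)C[C@@H]1C(C)=C
F6 | step 10 | 2-bromoallyl tert-butyldiphenylsilyl ether | C=C(Br)CO[Si](c1ccccc1)(c1ccccc1)C(C)(C)C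
F7 | step 5 | syn-epoxy alcohol of trans-carveol (ring epoxide cis to hydroxyl) | C1[C@H]2O[C@@]2(C)[C@@H](O)C[C@@H]1C(C)=C
F8 | step 5 | triisopropylsilyl ether of F7 | C1[C@H]2O[C@@]2(C)[C@@H](O[Si](C(C)C)(C(C)C)C(C)C)C[C@@H]1C(C)=C
F9 | step 5 | hydroxy selenide (tertiary alcohol at the methyl-bearing carbon, phenylselanyl on the neighbouring ring CH, trans) | C1[C@H]([Se]c2ccccc2)[C@@](C)(O)[C@@H](O[Si](C(C)C)(C(C)C)C(C)C)C[C@@H]1C(C)=C
F10 | step 5 | tertiary allylic alcohol (1-methyl-4-isopropenyl-6-(triisopropylsilyloxy)cyclohex-2-en-1-ol) | C1=C[C@@](C)(O)[C@@H](O[Si](C(C)C)(C(C)C)C(C)C)C[C@@H]1C(C)=C
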